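East gets more reagent than south-east, south-east more time and a warm finish, so we put both on one scale before we commit.

| setting | red | violet | south-east | east |
|---|---|---|---|---|
| solid substrate | 10 mM | 10 mM | 10 mM | 10 mM |
| reagent | 8.4 mM (fed, over 100 min) | 43 mM (fed, over 100 min) | 15.0 mM (fed, over 100 min) | 50.0 mM (fed, over 100 min) |
| temperature | −25 °C | −10 °C |  |  |
| remark | run made earlier | run made earlier | at −20 °C until 50 min, from then on at 0 °C | at −20 °C throughout |
| time |  |  | 1.5 h | 0.50 h |

| run | time / min | target / % |
|---|---|---|
| red | 8.00 | 0 |
| red | 12.0 | 0.2 |
| red | 15.0 | 0 |
| red | 25.0 | 0.2 |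
| red | 40.0 | 1.2 |
| red | 60.0 | 2.8 |
| red | 90.0 | 7.4 |
| violet | 3.00 | 0.5 |
| violet | 10.0 | 0.3 |
| violet | 15.0 | 1.5 |
| violet | 25.0 | 7.0 |
| violet | 30.0 | 11.1 |
| violet | 50.0 | 36.1 |
| violet | 60.0 | 49.5 |

(standard deviation of a reading: 0.5 percentage points)

- given per volume of solution although it is solid: solid substrate
- the numbers in the tables scatter with a standard deviation of 0.5 percentage points
- at the start none of the solid substrate is in solution
- what has only dissolved of solid substrate counts as not reacted
- percentages count the whole charge, also what has not yet gone in

* the winner by amount of target, in percent of the solid substrate charged; "neither" if no more than 2 percentage points parts them (south-east / east / neither)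
* how much target is there at the end, in percent of the solid substrate charged: south-east
* how much target is there at the end, in percent of the solid substrate charged: east

Under a steady feed, the time integral of the reagent gone in is its exposure: charge × time² / (2 × dosing time). The zero of our scale is a flask where target follows exposure in proportion. The last red reading gives 2.18 × 10⁻⁴ mM⁻¹ min⁻¹ of the charge per unit of exposure, and the last violet reading 6.40 × 10⁻⁴ mM⁻¹ min⁻¹. Together they give 39.0 kJ mol⁻¹, our warming energy, the apparent activation energy of target per exposure. It puts the yield at 3.16 × 10⁻⁴ mM⁻¹ min⁻¹ at −20 °C and 0.00123 mM⁻¹ min⁻¹ at 0 °C.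

For south-east, the whole exposure taken cold gives a floor of 19.2%, and taken warm a ceiling of 74.7%. Split at 50 min, it gives our own figure, 57.5%. For east, the whole exposure gives a ceiling of 7.11%. The red run still reads 0.2% at 25.0 min, so counting exposure from that time gives a floor of 2.17%. South-east's floor stands above east's ceiling, so we back south-east.

The forecast also names south-east, with 56% for south-east and 5.5% for east, reading “a lag, then growth” in the runs. Both figures lie inside our brackets, its south-east figure a little below ours.

The flask gives 75.5% for south-east and 2.88% for east. The winner stands, and east falls inside its bracket, but south-east ends just above our ceiling and 19 percentage points above the forecast.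

    intermediate → target (k = 0.0390 min⁻¹, Ea = 74.0 kJ mol⁻¹)
    starting material + reagent → intermediate + released group (k = 2.90 M⁻¹ min⁻¹, Ea = 53.0 kJ mol⁻¹)
    solid substrate ⇌ starting material, rate k3*(cs3 - [starting material]) while solid is left; crystals form when [starting material] > cs3 (solubility = 7.80 mM, k = 0.0170 min⁻¹)
    (constants at −20 °C)

Watch the warm stage. South-east held at −20 °C gives 26.2% against 75.5%, and the second temperature is the main reason. Our warming energy multiplies the yield by 3.88 across the change, yet both steps in the scheme have higher activation energies. At 0.833 h, the time of the change, south-east also holds 52.6% of its charge as solid substrate and 8.19% as intermediate, stages that exposure does not count.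

For east repeated at 5 °C, the warming energy gives 0.00167 mM⁻¹ min⁻¹, hence a bracket from 11.5% to 37.7%. That flask gives 30.9%.

The earlier runs and the new flask were computed for an exercise; scatter was added.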